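**Plan**

- Cuts, in retrosynthetic order: the two acetate C–O bonds; the ring A bond C3–C4 (carbinol carbon to gem-dimethyl carbon); the side-chain bond C9–C11; the bonds C10–C1 and C10–CH3.
- This leads back to (R)-carvone (ring B with C17 and the isopropenyl group that holds C4, C18, C19), MeI, allyl bromide and a C6 iodide made from methyl (R)-3-methylglutarate.
- Forward: carvone is methylated and allylated at C10, the side chain is added to the carbonyl carbon (C9), the enone is transposed and reduced to the 7-ene with 9α-H, the allyl arm is oxidised to the C3 aldehyde, and ring A is closed last.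
- Enabling feature: in ring A the secondary carbinol C3 stands next to the fully substituted C4 carrying two methyl groups. This is the retron of a tertiary radical (hydrogen-atom transfer to an isopropenyl group) adding to an aldehyde, and both arms sit trans-diequatorial on C5 and C10 of ring B.
- Stereochemistry: C5 from (R)-carvone; C10 by alkylation anti to the isopropenyl group; C9 by axial protonation in the dissolving-metal reduction; C3 in the ring closure; C13 from the glutarate.

Key step: step 13

Remark: labdane numbering and α/β descriptors (C10 methyl = β) are kept for the ring-A-open (3,4-seco) intermediates; methyl (R)-3-methylglutarate and (R)-carvone are assumed to be purchased, and disiamylborane is assumed to be made in the flask from BH3·THF and 2-methylbut-2-ene.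

**Route**

Step 1
Reactants: 1 methyl (R)-3-methylglutarate [(3R)-5-methoxy-3-methyl-5-oxopentanoic acid]
Product: 2 methyl (3R)-5-hydroxy-3-methylpentanoate
Conditions: BH3·SMe2, THF, 0 °C → rt; MeOH, then aqueous work-up
Reagents that add atoms: none
Why: Borane reduces the carboxylic acid through its acyloxyborane much faster than the ester (chemoselective borane reduction), and the stereocenter is not touched.

Step 2
Reactants: 2 methyl (3R)-5-hydroxy-3-methylpentanoate
Product: 3 methyl (3R)-5-(tert-butyldimethylsilyloxy)-3-methylpentanoate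
Conditions: TBSCl, imidazole, DMF, rt
Reagents that add atoms: tert-butyldimethylsilyl chloride, CC(C)(C)[Si](C)(C)Cl
Why: Standard silylation of a primary alcohol, done at once so that the hydroxy ester cannot lactonise.

Step 3
Reactants: 3 methyl (3R)-5-(tert-butyldimethylsilyloxy)-3-methylpentanoate
Product: 4 (3S)-5-(tert-butyldimethylsilyloxy)-3-methylpentan-1-ol
Conditions: LiAlH4, THF, 0 °C
Reagents that add atoms: none
Why: Hydride reduction of the ester to the primary alcohol; the silyl ether is stable and the two chain ends stay differentiated.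

Step 4
Reactants: 4 (3S)-5-(tert-butyldimethylsilyloxy)-3-methylpentan-1-ol
Product: 5 tert-butyl{[(3R)-5-iodo-3-methylpentyl]oxy}dimethylsilane
Conditions: I2, PPh3, imidazole, CH2Cl2, 0 °C → rt
Reagents that add atoms: iodine, II
Why: Appel-type iodination of a primary alcohol through the alkoxyphosphonium salt (SN2 at CH2, stereocenter remote).

Step 5
Reactants: 6 (R)-carvone [(5R)-2-methyl-5-(prop-1-en-2-yl)cyclohex-2-en-1-one]
Product: 8 6-methylcarvone [(5R)-2,6-dimethyl-5-(prop-1-en-2-yl)cyclohex-2-en-1-one; both C6 epimers], via lithium dienolate of carvone 7 (not isolated)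
Conditions: LiN(i-Pr)2, THF, −78 °C; MeI, −78 → 0 °C
Reagents that add atoms: iodomethane, CI
Why: Kinetic α'-deprotonation gives the cross-conjugated dienolate, which is C-methylated (enolate alkylation); the configuration of the new center does not matter because it is planarised in step 6.

Step 6
Reactants: 8 6-methylcarvone
Product: 10 (5S,6S)-6-allyl-2,6-dimethyl-5-(prop-1-en-2-yl)cyclohex-2-en-1-one (allyl trans to isopropenyl; methyl cis), via lithium enolate of 6-methylcarvone 9 (not isolated)
Conditions: LiN(i-Pr)2, THF, −78 → 0 °C; allyl bromide, DMPU, −78 °C → rt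
Reagents that add atoms: allyl bromide, C=CCBr
Why: Enolate alkylation in which allyl bromide should approach the trisubstituted enolate anti to the neighbouring isopropenyl group, which sets the quaternary C10 with its methyl cis to the isopropenyl group.

Step 7
Reactants: 5 tert-butyl{[(3R)-5-iodo-3-methylpentyl]oxy}dimethylsilane; 10 (5S,6S)-6-allyl-2,6-dimethyl-5-(prop-1-en-2-yl)cyclohex-2-en-1-one
Product: 12 15-(tert-butyldimethylsilyloxy)-3,4-seco-labda-2,4(18),7-trien-9-ol (13S; C9 epimers), via (S)-5-(tert-butyldimethylsilyloxy)-3-methylpentyllithium 11 (not isolated)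
Conditions: 5, t-BuLi (2 equiv per iodide), Et2O/pentane, −78 °C; then 10, −78 → 0 °C; aq NH4Cl
Reagents that add atoms: none
Why: Lithium–iodine exchange gives the primary alkyllithium, which adds 1,2 to the enone carbonyl (no α-hydrogen on the quaternary side); the carbinol configuration is erased in step 8.

Step 8
Reactants: 12 15-(tert-butyldimethylsilyloxy)-3,4-seco-labda-2,4(18),7-trien-9-ol
Product: 13 15-(tert-butyldimethylsilyloxy)-3,4-seco-labda-2,4(18),8-trien-7-one [(4S,5S)-4-allyl-2,4-dimethyl-5-isopropenyl-3-(side chain)cyclohex-2-en-1-one]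
Conditions: pyridinium chlorochromate [C5H5NH][CrO3Cl], NaOAc, 4 Å sieves, CH2Cl2, rt
Reagents that add atoms: pyridinium chlorochromate, [O-][Cr](=O)(=O)Cl.c1cc[nH+]cc1
Why: Babler–Dauben oxidative 1,3-transposition: the tertiary allylic chromate ester rearranges by a [3,3] shift to C7 and is oxidised to the enone, which puts the side chain on the β-carbon C9 (the carbonyl oxygen comes from the chromate).

Step 9
Reactants: 13 15-(tert-butyldimethylsilyloxy)-3,4-seco-labda-2,4(18),8-trien-7-one
Product: 15 15-(tert-butyldimethylsilyloxy)-3,4-seco-labda-2,4(18),7-trien-7-yl trifluoromethanesulfonate (9α-H), via lithium 7-enolate 14 (not isolated)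
Conditions: Li, liquid NH3/THF, t-BuOH (1 equiv), −78 °C; isoprene; NH3 evaporated; PhNTf2, THF, −78 °C → rt
Reagents that add atoms: N-phenylbis(trifluoromethanesulfonimide), O=S(=O)(N(c1ccccc1)S(=O)(=O)C(F)(F)F)C(F)(F)F
Why: Dissolving-metal enone reduction with trapping of the regiodefined enolate on oxygen (reductive enolate triflation); C9 should be protonated axially on the α face, anti to the pseudo-axial C10 methyl, in the half-chair that keeps the isopropenyl group, the allyl group and the side chain equatorial.

Step 10
Reactants: 15 15-(tert-butyldimethylsilyloxy)-3,4-seco-labda-2,4(18),7-trien-7-yl trifluoromethanesulfonate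
Product: 16 15-(tert-butyldimethylsilyloxy)-3,4-seco-labda-2,4(18),7-triene (5α-H, 9α-H, 10β-CH3, 13S)
Conditions: Pd(OAc)2 (cat.), PPh3, Bu3N, HCO2H, DMF, 60 °C
Reagents that add atoms: none
Why: Palladium-catalysed formate reduction of the enol triflate (oxidative addition to zerovalent palladium, formate exchange, loss of CO2, C–H reductive elimination) fixes the double bond at C7=C8 without touching C9.

Step 11
Reactants: 16 15-(tert-butyldimethylsilyloxy)-3,4-seco-labda-2,4(18),7-triene
Product: 18 15-(tert-butyldimethylsilyloxy)-3,4-seco-labda-4(18),7-dien-3-ol, via 3-(disiamylboryl) adduct 17 (not isolated)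
Conditions: Sia2BH [(Me2CHCHMe)2BH], THF, 0 °C; then NaOH, H2O2, 0 °C → rt
Reagents that add atoms: hydrogen peroxide, OO
Why: Hydroboration–oxidation with a bulky dialkylborane, which should take the monosubstituted vinyl group anti-Markovnikov in preference to the hindered 1,1-disubstituted isopropenyl group and the trisubstituted ring alkene.

Step 12
Reactants: 18 15-(tert-butyldimethylsilyloxy)-3,4-seco-labda-4(18),7-dien-3-ol
Product: 19 15-(tert-butyldimethylsilyloxy)-3,4-seco-labda-4(18),7-dien-3-al
Conditions: Dess–Martin periodinane, NaHCO3, CH2Cl2, 0 °C → rt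
Reagents that add atoms: none
Why: Mild Dess–Martin oxidation of the primary alcohol to the aldehyde without over-oxidation or alkene migration.

Step 13
Reactants: 19 15-(tert-butyldimethylsilyloxy)-3,4-seco-labda-4(18),7-dien-3-al
Product: 22 15-(tert-butyldimethylsilyloxy)labd-7-en-3β-ol (5α-H, 9α-H, 10β-CH3, 13S), via tertiary C4 radical 20 (not isolated), via C3 alkoxyl radical 21 (not isolated)
Conditions: Fe(acac)3 (0.5 equiv), PhSiH3 (2.5 equiv), degassed EtOH (0.02 M), 60 °C, argon
Reagents that add atoms: none
Why: An iron hydride formed from Fe(acac)3 and PhSiH3 transfers a hydrogen atom to the terminal CH2 of the isopropenyl group (Markovnikov), and the tertiary radical 20 adds to the formyl carbon to give alkoxyl radical 21, which is reduced by divalent iron and protonated by ethanol, so that trivalent iron is returned and the reversible addition is pulled forward. The closest known reaction type is the iron-mediated hydrogen-atom-transfer cyclization of alkene-tethered ketones, together with the related coupling of unactivated alkenes with aldehydes. Ring A closes in the 6-exo-trig mode onto the C=O bond through a chair transition state, and because the isopropenyl group on C5 and the propanal arm on C10 are trans-diequatorial on ring B, only the trans-fused decalin can form. C4 becomes the gem-dimethyl quaternary carbon and is not stereogenic; the new stereocenter C3 should be set by the formyl oxygen taking the pseudo-equatorial position of the chair, away from the axial hydrogens on C1 and C5, which gives the equatorial 3β-alcohol. The step needs hydrogen-atom transfer to the 1,1-disubstituted alkene and not to the hindered trisubstituted C7=C8 bond, which the rate difference and a limited amount of silane should secure, and it needs ring closure to outrun a second hydrogen transfer, which high dilution and the fast 6-exo addition to an aldehyde favour.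

Step 14
Reactants: 22 15-(tert-butyldimethylsilyloxy)labd-7-en-3β-ol
Product: 23 (13S)-labd-7-ene-3β,15-diol
Conditions: Bu4NF, THF, rt
Reagents that add atoms: none
Why: Fluoride cleavage of the primary silyl ether; no other group in the molecule reacts.

Step 15
Reactants: 23 (13S)-labd-7-ene-3β,15-diol
Product: 24 (13S)-labd-7-ene-3β,15-diyl diacetate (target)
Conditions: Ac2O, pyridine, DMAP (cat.), CH2Cl2, rt
Reagents that add atoms: acetic anhydride, CC(=O)OC(C)=O
Why: DMAP-catalysed acetylation of the primary alcohol and the hindered equatorial secondary alcohol with retention at C3.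

**Compound list**

1 | methyl (R)-3-methylglutarate | COC(=O)C[C@H](C)CC(O)=O | starting material
2 | methyl (3R)-5-hydroxy-3-methylpentanoate | COC(=O)C[C@H](C)CCO | intermediate
3 | methyl (3R)-5-(tert-butyldimethylsilyloxy)-3-methylpentanoate | COC(=O)C[C@H](C)CCO[Si](C)(C)C(C)(C)C | intermediate
4 | (3S)-5-(tert-butyldimethylsilyloxy)-3-methylpentan-1-ol | OCC[C@H](C)CCO[Si](C)(C)C(C)(C)C | intermediate
5 | tert-butyl{[(3R)-5-iodo-3-methylpentyl]oxy}dimethylsilane | ICC[C@H](C)CCO[Si](C)(C)C(C)(C)C | intermediate
6 | (R)-carvone | CC1=CC[C@H](CC1=O)C(C)=C | starting material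
7 | lithium dienolate of carvone | CC1=CC[C@H](C=C1O[Li])C(C)=C | intermediate
8 | 6-methylcarvone (C6 epimers) | CC1=CC[C@H](C(C)C1=O)C(C)=C | intermediate
9 | lithium enolate of 6-methylcarvone | CC1=CC[C@H](C(C)=C1O[Li])C(C)=C | intermediate
10 | (5S,6S)-6-allyl-2,6-dimethyl-5-(prop-1-en-2-yl)cyclohex-2-en-1-one | O=C1C(C)=CC[C@@H](C(C)=C)[C@]1(C)CC=C | intermediate
11 | (S)-5-(tert-butyldimethylsilyloxy)-3-methylpentyllithium | [Li]CC[C@H](C)CCO[Si](C)(C)C(C)(C)C | intermediate
12 | 15-(tert-butyldimethylsilyloxy)-3,4-seco-labda-2,4(18),7-trien-9-ol (C9 epimers) | CC(C)(C)[Si](C)(C)OCC[C@@H](C)CCC1(O)C(C)=CC[C@@H](C(C)=C)[C@]1(C)CC=C | intermediate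
13 | 15-(tert-butyldimethylsilyloxy)-3,4-seco-labda-2,4(18),8-trien-7-one | CC(C)(C)[Si](C)(C)OCC[C@@H](C)CCC1=C(C)C(=O)C[C@@H](C(C)=C)[C@]1(C)CC=C | intermediate
14 | lithium 7-enolate (9α-H) | CC(C)(C)[Si](C)(C)OCC[C@@H](C)CC[C@H]1C(C)=C(O[Li])C[C@@H](C(C)=C)[C@]1(C)CC=C | intermediate
15 | 15-(tert-butyldimethylsilyloxy)-3,4-seco-labda-2,4(18),7-trien-7-yl trifluoromethanesulfonate | CC(C)(C)[Si](C)(C)OCC[C@@H](C)CC[C@H]1C(C)=C(OS(=O)(=O)C(F)(F)F)C[C@@H](C(C)=C)[C@]1(C)CC=C | intermediate
16 | 15-(tert-butyldimethylsilyloxy)-3,4-seco-labda-2,4(18),7-triene | CC(C)(C)[Si](C)(C)OCC[C@@H](C)CC[C@H]1C(C)=CC[C@@H](C(C)=C)[C@]1(C)CC=C | intermediate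
17 | 3-(disiamylboryl) adduct of 16 | CC(C)(C)[Si](C)(C)OCC[C@@H](C)CC[C@H]1C(C)=CC[C@@H](C(C)=C)[C@]1(C)CCCB(C(C)C(C)C)C(C)C(C)C | intermediate
18 | 15-(tert-butyldimethylsilyloxy)-3,4-seco-labda-4(18),7-dien-3-ol | CC(C)(C)[Si](C)(C)OCC[C@@H](C)CC[C@H]1C(C)=CC[C@@H](C(C)=C)[C@]1(C)CCCO | intermediate
19 | 15-(tert-butyldimethylsilyloxy)-3,4-seco-labda-4(18),7-dien-3-al | CC(C)(C)[Si](C)(C)OCC[C@@H](C)CC[C@H]1C(C)=CC[C@@H](C(C)=C)[C@]1(C)CCC=O | intermediate
20 | tertiary C4 radical | CC(C)(C)[Si](C)(C)OCC[C@@H](C)CC[C@H]1C(C)=CC[C@@H]([C](C)C)[C@]1(C)CCC=O | intermediate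
21 | C3 alkoxyl radical | CC(C)(C)[Si](C)(C)OCC[C@@H](C)CC[C@H]1C(C)=CC[C@H]2C(C)(C)[C@@H]([O])CC[C@]12C | intermediate
22 | 15-(tert-butyldimethylsilyloxy)labd-7-en-3β-ol | CC(C)(C)[Si](C)(C)OCC[C@@H](C)CC[C@H]1C(C)=CC[C@H]2C(C)(C)[C@@H](O)CC[C@]12C | intermediate
23 | (13S)-labd-7-ene-3β,15-diol | OCC[C@@H](C)CC[C@H]1C(C)=CC[C@H]2C(C)(C)[C@@H](O)CC[C@]12C | intermediate
24 | (13S)-labd-7-ene-3β,15-diyl diacetate | CC(=O)OCC[C@@H](C)CC[C@H]1C(C)=CC[C@H]2C(C)(C)[C@@H](OC(C)=O)CC[C@]12C | target

**Count and risks**

Total steps: 15. Longest linear sequence: 13 (steps 1–4, then 7–15).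

Steps most likely to fail:

1. Step 13. What may go wrong: low facial selectivity in the addition of the tertiary radical to the formyl group (axial against equatorial oxygen), besides hydrogen delivery to the radical before it closes the ring. The fallback sets out from 22 as it comes from step 13 (mixed with its C3 epimer) and comes back to 22. Dess–Martin oxidation of the mixture gives the single ketone 15-(tert-butyldimethylsilyloxy)labd-7-en-3-one F1. NaBH4 in MeOH at 0 °C should then deliver hydride axially from the α face, away from the axial methyl groups on C4 and C10, to give the equatorial 3β-alcohol 22. C3 is thereby set by substrate-controlled hydride reduction and no longer in the radical step.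

2. Step 9. What may go wrong: protonation of C9 from the wrong face in the flexible monocycle, over-reduction, or incomplete O-trapping of the enolate. The fallback sets out from enone 13 and comes back to the route at triene 16, passing by 15 and step 10. Luche reduction (NaBH4, CeCl3, MeOH, −78 °C) should give by axial hydride attack the equatorial allylic alcohol 15-(tert-butyldimethylsilyloxy)-3,4-seco-labda-2,4(18),8-trien-7β-ol F2. A Mitsunobu reaction with 2-nitrobenzenesulfonylhydrazide (PPh3, diethyl azodicarboxylate, THF, −30 °C) gives with inversion the 7α-sulfonylhydrazine F3. On warming to rt this loses 2-nitrobenzenesulfinic acid to the 7α-monoalkyl diazene F4. Loss of N2 by a retro-ene shift then delivers hydrogen to the α face of C9 and moves the double bond to C7=C8, giving 16. The C9 configuration is here relayed from the C7 carbinol and no longer depends on the face of protonation.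

3. Step 11. What may go wrong: incomplete discrimination between the vinyl and the isopropenyl group in the hydroboration. The fallback sets out from triene 16 and comes back to the route at aldehyde 19, passing by 18 and step 12. A nitrite-modified, aldehyde-selective Wacker oxidation (PdCl2(PhCN)2, CuCl2, AgNO2, O2, t-BuOH/MeNO2, rt) oxidises only the monosubstituted alkene, at its terminal carbon; 1,1-disubstituted and trisubstituted alkenes do not react under these conditions. No new compound is made on the way.

**Further compounds**

F1 | step 13 | 15-(tert-butyldimethylsilyloxy)labd-7-en-3-one | CC(C)(C)[Si](C)(C)OCC[C@@H](C)CC[C@H]1C(C)=CC[C@H]2C(C)(C)C(=O)CC[C@]12C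
F2 | step 9 | 15-(tert-butyldimethylsilyloxy)-3,4-seco-labda-2,4(18),8-trien-7β-ol | CC(C)(C)[Si](C)(C)OCC[C@@H](C)CCC1=C(C)[C@@H](O)C[C@@H](C(C)=C)[C@]1(C)CC=C
F3 | step 9 | 7α-[1-(2-nitrophenylsulfonyl)hydrazinyl]-15-(tert-butyldimethylsilyloxy)-3,4-seco-labda-2,4(18),8-triene | CC(C)(C)[Si](C)(C)OCC[C@@H](C)CCC1=C(C)[C@H](N(N)S(=O)(=O)c2ccccc2[N+](=O)[O-])C[C@@H](C(C)=C)[C@]1(C)CC=C
F4 | step 9 | 7α-diazenyl-15-(tert-butyldimethylsilyloxy)-3,4-seco-labda-2,4(18),8-triene | CC(C)(C)[Si](C)(C)OCC[C@@H](C)CCC1=C(C)[C@H](N=N)C[C@@H](C(C)=C)[C@]1(C)CC=C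
F0 | step 11 | none | none
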